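**Retrosynthetic overview**
1. Target ⇒ C6–O acylation and removal of two silyl groups from a 2‑O‑silylated triol.
2. Five‑membered ring, closed second: the C4–C5 bond (farnesyl C10–C6) comes from a monocyclic 5,6‑epoxy isopropyl ketone. Trivalent‑titanium epoxide opening and radical addition to C=O give 4‑OH, H‑5 and 6‑OH in one step.
3. Side chain (C2–C4, C11–C13): aldol of a cycloheptadiene carbaldehyde with 3‑methylbutan‑2‑one. The new 2‑OH then directs the C5=C6 epoxidation.
4. Seven‑membered ring, closed first: the C10–C1 bond (farnesyl C1–C7) forms while the tertiary allylic C8–O bond breaks with allylic transposition, as in the cyclisation of nerolidyl diphosphate. It is run as a ring‑contracting dienolate Ireland–Claisen rearrangement of an unsaturated ε‑lactone.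
5. Lactone ⇒ (R)‑linalool + 2‑(diethoxyphosphoryl)propanoic acid (esterification, ozonolysis, intramolecular olefination).

Assumption: commercial (R)‑(−)‑linalool is used at the ee supplied (≥ 95 %). All atoms carry the daucane numbers of the target from step 1 on: C1 quaternary, C2 CHOH, C4 C(OH)iPr, C5 ring‑fusion CH, C6 CH–O, C8=C9, C10 CH2, C15 angular methyl.

**Route**

Step 1
Reactants: 1 (R)-(−)-linalool; 2 2-(diethoxyphosphoryl)propanoic acid
Product: 3 (3R)-3,7-dimethylocta-1,6-dien-3-yl 2-(diethoxyphosphoryl)propanoate (epimers at the phosphonate carbon)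
Conditions: DCC, DMAP (0.2 equiv), CH2Cl2, 0 °C to rt
Reagents that add atoms: none
Why: Steglich esterification; α‑phosphono acids are activated through a ketene‑like intermediate, so even the tertiary allylic alcohol is acylated without ionisation and its stereocentre (future C8) is untouched.

Step 2
Reactants: 3 (3R)-3,7-dimethylocta-1,6-dien-3-yl 2-(diethoxyphosphoryl)propanoate
Product: 4 (3R)-3-methyl-6-oxohex-1-en-3-yl 2-(diethoxyphosphoryl)propanoate
Conditions: O3 (1.0 equiv, titrated solution), CH2Cl2, −78 °C; Me2S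
Reagents that add atoms: ozone, [O-][O+]=O
Why: Chemoselective ozonolysis; the electron‑rich trisubstituted alkene reacts far faster than the monosubstituted vinyl group, so one equivalent of ozone gives only the C5 aldehyde and no stereocentre is touched.

Step 3
Reactants: 4 (3R)-3-methyl-6-oxohex-1-en-3-yl 2-(diethoxyphosphoryl)propanoate
Product: 5 (7R)-7-ethenyl-3,7-dimethyl-6,7-dihydro-5H-oxepin-2-one
Conditions: LiCl, DBU, MeCN, syringe‑pump addition (0.003 M), rt
Reagents that add atoms: none
Why: Intramolecular Horner–Wadsworth–Emmons olefination under Masamune–Roush conditions at high dilution; the seven‑membered ring allows only the ring‑cis C1=C5 enoate, and both phosphonate epimers converge on it.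

Step 4
Reactants: 5 (7R)-7-ethenyl-3,7-dimethyl-6,7-dihydro-5H-oxepin-2-one
Product: 7 tert-butyldimethylsilyl (1R)-1,5-dimethylcyclohepta-2,5-diene-1-carboxylate, via silyl ketene acetal 6 (not isolated)
Conditions: KN(SiMe3)2, TBSCl, THF–DMPU, −78 °C; then toluene, 80 °C
Reagents that add atoms: tert-butyldimethylsilyl chloride, CC(C)(C)[Si](C)(C)Cl
Why: Proposed new method: the base removes a γ‑hydrogen (C6–H) of the enoate and O‑silylation gives the cyclic dienol ketene acetal 6, in which C1=C2(OSi)–O–C8–C9=C10 is an allyl vinyl ether that can rearrange only through a boat‑like transition state with the vinyl group swinging over the face of C1 on which it sits, so that C10–C1 forms, C8–O breaks with allylic transposition (ring‑cis C8=C9), C5=C6 stays deconjugated, and the (R) centre of linalool is relayed fully to the (R) quaternary C1; the closest known reaction types are the ring‑contracting (alicyclic) Ireland–Claisen rearrangement of ω‑vinyl lactones and the deconjugative Ireland–Claisen rearrangement of allyl 2‑alkenoates.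

Step 5
Reactants: 7 tert-butyldimethylsilyl (1R)-1,5-dimethylcyclohepta-2,5-diene-1-carboxylate
Product: 8 (1R)-1,5-dimethylcyclohepta-2,5-diene-1-carbaldehyde
Conditions: iBu2AlH (1.1 equiv), CH2Cl2, −78 °C; aq. KNaC4H4O6 (tartrate)
Reagents that add atoms: none
Why: Partial reduction of a silyl ester; the hindered aluminium acetal survives at −78 °C and collapses to the aldehyde only on work‑up, and the α‑quaternary aldehyde can neither epimerise nor conjugate.

Step 6
Reactants: 8 (1R)-1,5-dimethylcyclohepta-2,5-diene-1-carbaldehyde; 9 3-methylbutan-2-one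
Product: 12 (1S)-1-[(1R)-1,5-dimethylcyclohepta-2,5-dien-1-yl]-1-hydroxy-4-methylpentan-3-one, via boron enolate 10 (not isolated), via boron aldolate 11 (not isolated)
Conditions: 9, (+)-Ipc2BCl, Et3N, Et2O, 0 °C; 8, −78 to −20 °C; H2O2, MeOH, pH 7 buffer
Reagents that add atoms: none
Why: Boron aldol reaction of a methyl ketone; Ipc2BCl/Et3N enolises 9 on the methyl side and the isopinocampheyl ligands of the (+)‑reagent steer the enolate to the si face of the non‑enolisable aldehyde, giving the (S) carbinol (2α‑oxygen) as the major epimer, the minor one being removed by chromatography.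

Step 7
Reactants: 12 (1S)-1-[(1R)-1,5-dimethylcyclohepta-2,5-dien-1-yl]-1-hydroxy-4-methylpentan-3-one
Product: 13 (1S)-1-[(1R,2S,7S)-2,5-dimethyl-8-oxabicyclo[5.1.0]oct-4-en-2-yl]-1-hydroxy-4-methylpentan-3-one (5α,6α-epoxide)
Conditions: VO(acac)2 (5 mol %), tBuOOH (1.2 equiv), CH2Cl2, 0 °C to rt
Reagents that add atoms: tert-butyl hydroperoxide, CC(C)(C)OO
Why: Hydroxyl‑directed vanadium epoxidation; the vanadate ester of the homoallylic 2‑OH delivers oxygen to the nearer C5=C6 alkene rather than to the bishomoallylic C8=C9, and only from the ring face that carries the side chain (anti to C15), which fixes the 6α‑oxygen.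

Step 8
Reactants: 13 (1S)-1-[(1R,2S,7S)-2,5-dimethyl-8-oxabicyclo[5.1.0]oct-4-en-2-yl]-1-hydroxy-4-methylpentan-3-one
Product: 14 triethylsilyl ether of 13 at the C2 oxygen
Conditions: TESCl, imidazole, DMF, 0 °C to rt
Reagents that add atoms: chlorotriethylsilane, CC[Si](Cl)(CC)CC
Why: Standard silylation; it masks the only other secondary hydroxyl of the final triol so that the later acylation can occur only at 6‑OH, and no stereocentre is touched.

Step 9
Reactants: 14 triethylsilyl ether of 13 at the C2 oxygen
Product: 15 (1S,3R,3aS,4S,8aR)-6,8a-dimethyl-3-(propan-2-yl)-1-[(triethylsilyl)oxy]-1,2,3,3a,4,5,8,8a-octahydroazulene-3,4-diol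
Conditions: Cp2TiCl2 (2.5 equiv), Mn dust (8 equiv), THF, rt, slow addition of 14 (0.01 M); aq. NaH2PO4
Reagents that add atoms: none
Why: RajanBabu–Nugent epoxide opening followed by the known titanocene‑mediated addition of an epoxide‑derived radical to a ketone; Cp2TiCl cleaves the congested C5–O bond (titanium stays on the less hindered C6 oxygen, which keeps its α configuration), the C5 radical adds 5‑exo to the isopropyl ketone, and because this addition is reversible until a second Cp2TiCl reduces the alkoxyl radical, the more stable trans‑fused alkoxide is drained off, with the new C4–C5 bond equatorial and anti to the bulky C6 titanoxy group (H‑5 α) and the isopropyl group on the open α face away from C15 and C6 (4‑OH β).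

Step 10
Reactants: 16 4-hydroxybenzoic acid
Product: 18 4-[(tert-butyldimethylsilyl)oxy]benzoic acid, via bis-silylated acid 17 (not isolated)
Conditions: TBSCl (2.2 equiv), imidazole, DMF, rt; then THF–H2O–AcOH, rt
Reagents that add atoms: tert-butyldimethylsilyl chloride, CC(C)(C)[Si](C)(C)Cl
Why: Exhaustive silylation followed by selective hydrolysis; the silyl ester is far more labile to aqueous acid than the aryl silyl ether.

Step 11
Reactants: 15 (1S,3R,3aS,4S,8aR)-6,8a-dimethyl-3-(propan-2-yl)-1-[(triethylsilyl)oxy]-1,2,3,3a,4,5,8,8a-octahydroazulene-3,4-diol; 18 4-[(tert-butyldimethylsilyl)oxy]benzoic acid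
Product: 19 (1S,3R,3aS,4S,8aR)-3-hydroxy-6,8a-dimethyl-3-(propan-2-yl)-1-[(triethylsilyl)oxy]-1,2,3,3a,4,5,8,8a-octahydroazulen-4-yl 4-[(tert-butyldimethylsilyl)oxy]benzoate
Conditions: DCC, DMAP, CH2Cl2, rt to 40 °C
Reagents that add atoms: none
Why: Steglich esterification; only the secondary 6‑OH is free to react, the tertiary 4‑OH being inert under these conditions, and the C6–O bond is not broken so the 6α configuration is retained.

Step 12
Reactants: 19 (1S,3R,3aS,4S,8aR)-3-hydroxy-6,8a-dimethyl-3-(propan-2-yl)-1-[(triethylsilyl)oxy]-1,2,3,3a,4,5,8,8a-octahydroazulen-4-yl 4-[(tert-butyldimethylsilyl)oxy]benzoate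
Product: 20 target
Conditions: HF·pyridine, pyridine, THF, 0 °C to rt
Reagents that add atoms: none
Why: Fluoride‑driven global desilylation; buffered HF removes the aryl and alkyl silyl ethers while leaving the ester, the tertiary alcohol and the trisubstituted alkene untouched.

**Compound list**
1 | (R)-(−)-linalool | C=C[C@](C)(O)CCC=C(C)C | starting material
2 | 2-(diethoxyphosphoryl)propanoic acid | CCOP(=O)(OCC)C(C)C(=O)O | starting material
3 | (3R)-3,7-dimethylocta-1,6-dien-3-yl 2-(diethoxyphosphoryl)propanoate | CCOP(=O)(OCC)C(C)C(=O)O[C@@](C)(C=C)CCC=C(C)C | intermediate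
4 | (3R)-3-methyl-6-oxohex-1-en-3-yl 2-(diethoxyphosphoryl)propanoate | CCOP(=O)(OCC)C(C)C(=O)O[C@@](C)(C=C)CCC=O | intermediate
5 | (7R)-7-ethenyl-3,7-dimethyl-6,7-dihydro-5H-oxepin-2-one | C=C[C@@]1(C)CCC=C(C)C(=O)O1 | intermediate
6 | (2R)-7-[(tert-butyldimethylsilyl)oxy]-2-ethenyl-2,6-dimethyl-2,3-dihydrooxepine | C=C[C@@]1(C)CC=CC(C)=C(O[Si](C)(C)C(C)(C)C)O1 | intermediate
7 | tert-butyldimethylsilyl (1R)-1,5-dimethylcyclohepta-2,5-diene-1-carboxylate | O=C(O[Si](C)(C)C(C)(C)C)[C@@]1(C)C=CCC(C)=CC1 | intermediate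
8 | (1R)-1,5-dimethylcyclohepta-2,5-diene-1-carbaldehyde | O=C[C@@]1(C)C=CCC(C)=CC1 | intermediate
9 | 3-methylbutan-2-one | CC(=O)C(C)C | starting material
10 | 3-methylbut-1-en-2-yl bis[(+)-isopinocampheyl]borinate | C=C(OB([C@H]1C[C@H]2C[C@@H]([C@@H]1C)C2(C)C)[C@H]1C[C@H]2C[C@@H]([C@@H]1C)C2(C)C)C(C)C | intermediate
11 | bis[(+)-isopinocampheyl]borinate of 12 at the C2 oxygen | CC(C)C(=O)C[C@H](OB([C@H]1C[C@H]2C[C@@H]([C@@H]1C)C2(C)C)[C@H]1C[C@H]2C[C@@H]([C@@H]1C)C2(C)C)[C@@]1(C)C=CCC(C)=CC1 | intermediate
12 | (1S)-1-[(1R)-1,5-dimethylcyclohepta-2,5-dien-1-yl]-1-hydroxy-4-methylpentan-3-one | CC(C)C(=O)C[C@H](O)[C@@]1(C)C=CCC(C)=CC1 | intermediate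
13 | (1S)-1-[(1R,2S,7S)-2,5-dimethyl-8-oxabicyclo[5.1.0]oct-4-en-2-yl]-1-hydroxy-4-methylpentan-3-one | CC(C)C(=O)C[C@H](O)[C@@]1(C)[C@H]2O[C@H]2CC(C)=CC1 | intermediate
14 | triethylsilyl ether of 13 at the C2 oxygen | CC(C)C(=O)C[C@H](O[Si](CC)(CC)CC)[C@@]1(C)[C@H]2O[C@H]2CC(C)=CC1 | intermediate
15 | (1S,3R,3aS,4S,8aR)-6,8a-dimethyl-3-(propan-2-yl)-1-[(triethylsilyl)oxy]-1,2,3,3a,4,5,8,8a-octahydroazulene-3,4-diol | CC1=CC[C@]2(C)[C@@H]([C@@H](O)C1)[C@](O)(C(C)C)C[C@@H]2O[Si](CC)(CC)CC | intermediate
16 | 4-hydroxybenzoic acid | OC(=O)c1ccc(O)cc1 | starting material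
17 | tert-butyldimethylsilyl 4-[(tert-butyldimethylsilyl)oxy]benzoate | CC(C)(C)[Si](C)(C)Oc1ccc(cc1)C(=O)O[Si](C)(C)C(C)(C)C | intermediate
18 | 4-[(tert-butyldimethylsilyl)oxy]benzoic acid | CC(C)(C)[Si](C)(C)Oc1ccc(cc1)C(=O)O | intermediate
19 | 2-O-triethylsilyl, phenol-O-tert-butyldimethylsilyl derivative of the target | CC1=CC[C@]2(C)[C@@H]([C@@H](OC(=O)c3ccc(O[Si](C)(C)C(C)(C)C)cc3)C1)[C@](O)(C(C)C)C[C@@H]2O[Si](CC)(CC)CC | intermediate
20 | (1S,3R,3aS,4S,8aR)-1,3-dihydroxy-6,8a-dimethyl-3-(propan-2-yl)-1,2,3,3a,4,5,8,8a-octahydroazulen-4-yl 4-hydroxybenzoate | CC1=CC[C@]2(C)[C@@H]([C@@H](OC(=O)c3ccc(O)cc3)C1)[C@](O)(C(C)C)C[C@@H]2O | target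

**Step count**
Total step count: 12. Longest linear sequence: 11 (steps 1–9, 11, 12).

**Three steps most likely to fail**

Step 9 is the riskiest. Kinetic closure onto the C5 radical could favour the cis ring fusion. Reduction of the radical by a second Cp2TiCl would deoxygenate the epoxide back to the alkene.
The fallback replaces the radical by a regiospecific enolate whose aldol closure can equilibrate. It sets out from 14.
- Oxidative epoxide opening at the less hindered C6 (DMSO, TMSOTf, CH2Cl2, −78 °C, then Et3N) gives the 5α‑(trimethylsilyloxy) 6‑ketone F1.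
- SmI2 in THF at −78 °C expels the α‑silyloxy group and generates the enolate of trivalent samarium only at C5, so C7 and the C8=C9 alkene are not disturbed. This enolate closes reversibly onto the isopropyl ketone to give the chelated trans‑fused 4β‑hydroxy 6‑ketone F2.
- Hydroxyl‑directed reduction with Me4NBH(OAc)3 (MeCN–AcOH, −30 °C) delivers hydride from the β face. This comes back to the route at 15.

Step 4 may fail in two ways. The extra unsaturation flattens the lactone ring and could raise the barrier of the boat transition state. The dienolate could also be silylated or decomposed unproductively.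
The fallback abandons the enolate and works at the aldehyde oxidation level. It sets out from 5.
- iBu2AlH at −78 °C gives the unsaturated lactol F3.
- Catalytic PPTS with molecular sieves in refluxing toluene removes water in a 1,4 sense to give the cyclic dienol ether F4.
- F4 undergoes a neutral aliphatic Claisen rearrangement in the same flask, with the same chirality transfer. This comes back to the route at 8 and skips step 5.

Step 7 may lose chemoselectivity, because the trisubstituted C8=C9 alkene is intrinsically more nucleophilic and is still within reach of the vanadate.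
The fallback masks that alkene. It sets out from 12.
- One equivalent of pyridinium tribromide at −40 °C adds bromine only to the electron‑rich C8=C9 bond, giving the 8,9‑dibromide F5.
- The same VO(acac)2/tBuOOH epoxidation now has a single alkene to attack and gives the epoxy dibromide F6.
- Zn dust in EtOH at 0 °C restores the alkene. This comes back to the route at 13.

**Further compounds**
F1 | step 9 | (1S)-1-{1,5-dimethyl-3-oxo-2-[(trimethylsilyl)oxy]cyclohept-5-en-1-yl}-4-methyl-1-[(triethylsilyl)oxy]pentan-3-one (5α-silyloxy 6-ketone) | CC(C)C(=O)C[C@H](O[Si](CC)(CC)CC)[C@@]1(C)[C@@H](O[Si](C)(C)C)C(=O)CC(C)=CC1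
F2 | step 9 | trans-fused 4β-hydroxy-2α-[(triethylsilyl)oxy]dauc-8-en-6-one | CC1=CC[C@]2(C)[C@@H](C(=O)C1)[C@](O)(C(C)C)C[C@@H]2O[Si](CC)(CC)CC
F3 | step 4 | (7R)-7-ethenyl-3,7-dimethyl-2,5,6,7-tetrahydrooxepin-2-ol (anomers) | C=C[C@@]1(C)CCC=C(C)C(O)O1
F4 | step 4 | (2R)-2-ethenyl-2,6-dimethyl-2,3-dihydrooxepine | C=C[C@@]1(C)CC=CC(C)=CO1
F5 | step 7 | 8,9-dibromide of 12 (trans addition, two diastereomers) | CC(C)C(=O)C[C@H](O)[C@@]1(C)C=CCC(C)(Br)C(Br)C1
F6 | step 7 | 8,9-dibromide of 13 (5α,6α-epoxide) | CC(C)C(=O)C[C@H](O)[C@@]1(C)[C@H]2O[C@H]2CC(C)(Br)C(Br)C1
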